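**Retrosynthetic overview** (ring numbering as in the target name: C1 carries CO2H, C5 the methylidene, C6 the OH, C10 the ester oxygen)

1. Target ⇒ desilylation and tert-butyl ester cleavage, then O-acylation, of a macrocyclic 10-hydroxy ester.
2. Key disconnection C10–C11: ring-closing allylboration. C11 is the β-carbon of the acrylate and natively electrophilic; as a 2-(alkoxycarbonyl)allylboronate it acts as an ester homoenolate and attacks the aldehyde carbon C10. Boron-to-carbinol chirality transfer sets C10 and the enoate geometry.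
3. Seco-aldehyde ⇒ C5–C6 asymmetric Nozaki–Hiyama–Kishi coupling of an alkenyl iodide with symmetric 3,3-dimethylpentanedial; this sets C6 and needs no end differentiation.
4. Alkenyl iodide/allylboronate ⇒ Morita–Baylis–Hillman adduct of 4-iodopent-4-enal and tert-butyl acrylate, through the rearranged allylic bromide and an asymmetric copper-catalysed SN2′ borylation.
5. Ring order: there is one ring, the 11-membered carbocycle; it is closed in the key step, third from last.

Assumption: 3,3-dimethylpentane-1,5-diol (1) is bought (otherwise one LiAlH4 reduction from 3,3-dimethylglutaric anhydride), and the enantiomer of each chiral ligand is assigned by analogy and would be confirmed or swapped on the first run.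

**Route**

Step 1
Reactants: 1 3,3-dimethylpentane-1,5-diol
Product: 2 3,3-dimethylpentanedial
Conditions: (COCl)2, DMSO, CH2Cl2, −78 °C; Et3N, to rt
Reagents that add atoms: none
Why: Swern oxidation activates both hydroxyls before base is added, so the dialdehyde forms without the lactol or lactone that stepwise oxidants give from a 1,5-diol.

Step 2
Reactants: 3 pent-4-yn-1-ol
Product: 4 4-iodopent-4-en-1-ol
Conditions: NaI, Me3SiCl, H2O, MeCN, rt
Reagents that add atoms: sodium iodide [Na+].[I-]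
Why: Markovnikov hydroiodination of the terminal alkyne by HI generated in situ gives the 2-iodo-1-alkene needed for the later chromium coupling.

Step 3
Reactants: 4 4-iodopent-4-en-1-ol
Product: 5 4-iodopent-4-enal
Conditions: Dess–Martin periodinane, CH2Cl2, 0 °C to rt
Reagents that add atoms: none
Why: Dess–Martin oxidation of the primary alcohol stops at the aldehyde under neutral conditions and leaves the alkenyl iodide untouched.

Step 4
Reactants: 5 4-iodopent-4-enal; 6 tert-butyl acrylate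
Product: 7 tert-butyl 3-hydroxy-6-iodo-2-methylidenehept-6-enoate (racemic)
Conditions: 3-hydroxyquinuclidine (0.3 equiv), MeOH (0.75 equiv), neat in 6 (3 equiv), rt, 4 d
Reagents that add atoms: none
Why: Morita–Baylis–Hillman reaction (amine adds to the acrylate, the zwitterionic enolate adds to the aldehyde, the amine is expelled); the racemic carbinol centre is erased in step 5.

Step 5
Reactants: 7 tert-butyl 3-hydroxy-6-iodo-2-methylidenehept-6-enoate
Product: 8 tert-butyl (2Z)-2-(bromomethyl)-6-iodohepta-2,6-dienoate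
Conditions: N-bromosuccinimide, Me2S, CH2Cl2, 0 °C to rt
Reagents that add atoms: N-bromosuccinimide O=C1CCC(=O)N1Br
Why: Bromodimethylsulfonium activation of the hydroxyl and SN2′ delivery of bromide give the thermodynamically preferred single (2Z) allylic bromide without acid, so the tert-butyl ester survives.

Step 6
Reactants: 8 tert-butyl (2Z)-2-(bromomethyl)-6-iodohepta-2,6-dienoate
Product: 9 tert-butyl (3R)-6-iodo-2-methylidene-3-(4,4,5,5-tetramethyl-1,3,2-dioxaborolan-2-yl)hept-6-enoate
Conditions: CuCl (5 mol%), (S,S)-2,3-bis(tert-butylmethylphosphino)quinoxaline (6 mol%), B2pin2 (1.0 equiv), LiOtBu (1.0 equiv, slow addition), THF, −40 °C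
Reagents that add atoms: bis(pinacolato)diboron CC1(C)OB(OC1(C)C)B1OC(C)(C)C(C)(C)O1
Why: Proposed new method: the copper–boryl species adds to the β-carbon (C3) of the enoate and the copper enolate expels bromide (conjugate borylation then β-elimination, a formal SN2′ substitution that moves boron to the secondary carbon), with the chiral bisphosphine fixing the face of boryl delivery to give 3R; the closest known reactions are the copper-catalysed enantioselective γ-borylation of (Z)-allylic carbonates and the asymmetric β-borylation of enoates.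

Step 7
Reactants: 9 tert-butyl (3R)-6-iodo-2-methylidene-3-(4,4,5,5-tetramethyl-1,3,2-dioxaborolan-2-yl)hept-6-enoate; 2 3,3-dimethylpentanedial (3 equiv)
Product: 11 tert-butyl (3R,7S)-9,9-dimethyl-2,6-dimethylidene-11-oxo-3-(4,4,5,5-tetramethyl-1,3,2-dioxaborolan-2-yl)-7-[(triethylsilyl)oxy]undecanoate, via chromium alkoxide 10 (not isolated)
Conditions: CrCl2 (10 mol%), (R)-N-[2-(4-tert-butyl-4,5-dihydro-1,3-oxazol-2-yl)-6-methylphenyl]methanesulfonamide (11 mol%), Et3N (11 mol%), NiCl2·(2,9-dimethyl-1,10-phenanthroline) (2 mol%), Mn powder, LiCl, Et3SiCl, MeCN, rt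
Reagents that add atoms: chlorotriethylsilane CC[Si](Cl)(CC)CC
Why: Catalytic asymmetric Nozaki–Hiyama–Kishi coupling, in which the alkenylchromium species adds to the Re face of one aldehyde of 2 under control of the sulfonamide ligand to set 7S; Et3SiCl releases the chromium alkoxide as the silyl ether (no lactol can form), excess 2 suppresses double addition, and the ester-deactivated allylboronate does not add to aldehydes at rt without a strong Lewis acid.

Step 8
Reactants: 11 tert-butyl (3R,7S)-9,9-dimethyl-2,6-dimethylidene-11-oxo-3-(4,4,5,5-tetramethyl-1,3,2-dioxaborolan-2-yl)-7-[(triethylsilyl)oxy]undecanoate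
Product: 13 tert-butyl (1E,6S,10S)-10-hydroxy-8,8-dimethyl-5-methylidene-6-[(triethylsilyl)oxy]cycloundec-1-ene-1-carboxylate, via macrocyclic borate 12 (not isolated)
Conditions: Sc(OTf)3 (20 mol%), CH2Cl2, slow addition to 2 mM, 0 °C to rt; aqueous NaHCO3 work-up
Reagents that add atoms: none
Why: Proposed new method: the allylboronate is a masked ester homoenolate whose CH2 terminus (the acrylate β-carbon, normally an electrophile) is delivered to the aldehyde carbon through a closed six-membered chair transition state activated by Sc(OTf)3, with the C3 side chain pseudo-axial (it avoids A-1,2 strain with the ester and the pinacolate) and the aldehyde chain equatorial, so the 3R boron-bearing centre is traded for 10S and the 1E enoate in which the two ring carbons are cis; the closest known reactions are Sc(OTf)3-catalysed additions of 2-(alkoxycarbonyl)allylboronates and chirality-transferring additions of α-substituted allylboronates, the new element being closure of an 11-membered ring.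

Step 9
Reactants: 13 tert-butyl (1E,6S,10S)-10-hydroxy-8,8-dimethyl-5-methylidene-6-[(triethylsilyl)oxy]cycloundec-1-ene-1-carboxylate; 14 3-methylbutanoic anhydride
Product: 15 tert-butyl (1E,6S,10S)-8,8-dimethyl-5-methylidene-10-[(3-methylbutanoyl)oxy]-6-[(triethylsilyl)oxy]cycloundec-1-ene-1-carboxylate
Conditions: 4-(dimethylamino)pyridine (10 mol%), pyridine/CH2Cl2, 0 °C to rt
Reagents that add atoms: none
Why: Nucleophilic-catalysis acylation of the only free hydroxyl; the C6 oxygen is silylated and the tert-butyl ester resists lactonisation.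

Step 10
Reactants: 15 tert-butyl (1E,6S,10S)-8,8-dimethyl-5-methylidene-10-[(3-methylbutanoyl)oxy]-6-[(triethylsilyl)oxy]cycloundec-1-ene-1-carboxylate
Product: 17 (1E,6S,10S)-6-hydroxy-8,8-dimethyl-5-methylidene-10-[(3-methylbutanoyl)oxy]cycloundec-1-ene-1-carboxylic acid, via trimethylsilyl ester 16 (not isolated)
Conditions: Me3SiOTf, 2,6-lutidine, CH2Cl2, 0 °C; then HF·pyridine, THF, 0 °C to rt
Reagents that add atoms: none
Why: Silyl triflate converts the tert-butyl ester into the silyl ester with loss of isobutene without protic acid (which would endanger the allylic alcohol and the exocyclic alkene), and buffered fluoride then removes both silyl groups while the isovalerate stays.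

**Compound list**

1 | 3,3-dimethylpentane-1,5-diol | OCCC(C)(C)CCO | starting material
2 | 3,3-dimethylpentanedial | O=CCC(C)(C)CC=O | intermediate
3 | pent-4-yn-1-ol | C#CCCCO | starting material
4 | 4-iodopent-4-en-1-ol | C=C(I)CCCO | intermediate
5 | 4-iodopent-4-enal | C=C(I)CCC=O | intermediate
6 | tert-butyl acrylate | C=CC(=O)OC(C)(C)C | starting material
7 | tert-butyl 3-hydroxy-6-iodo-2-methylidenehept-6-enoate (racemic) | C=C(I)CCC(O)C(=C)C(=O)OC(C)(C)C | intermediate
8 | tert-butyl (2Z)-2-(bromomethyl)-6-iodohepta-2,6-dienoate | C=C(I)CC/C=C(/C(=O)OC(C)(C)C)CBr | intermediate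
9 | tert-butyl (3R)-6-iodo-2-methylidene-3-(4,4,5,5-tetramethyl-1,3,2-dioxaborolan-2-yl)hept-6-enoate | C=C(I)CC[C@@H](B1OC(C)(C)C(C)(C)O1)C(=C)C(=O)OC(C)(C)C | intermediate
10 | dichloridochromium alkoxide of tert-butyl (3R,7S)-7-hydroxy-9,9-dimethyl-2,6-dimethylidene-11-oxo-3-(4,4,5,5-tetramethyl-1,3,2-dioxaborolan-2-yl)undecanoate (trivalent chromium, chiral ligand not drawn) | O=CCC(C)(C)C[C@H](O[Cr](Cl)Cl)C(=C)CC[C@@H](B1OC(C)(C)C(C)(C)O1)C(=C)C(=O)OC(C)(C)C | intermediate
11 | tert-butyl (3R,7S)-9,9-dimethyl-2,6-dimethylidene-11-oxo-3-(4,4,5,5-tetramethyl-1,3,2-dioxaborolan-2-yl)-7-[(triethylsilyl)oxy]undecanoate | O=CCC(C)(C)C[C@H](O[Si](CC)(CC)CC)C(=C)CC[C@@H](B1OC(C)(C)C(C)(C)O1)C(=C)C(=O)OC(C)(C)C | intermediate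
12 | tert-butyl (1E,6S,10S)-8,8-dimethyl-5-methylidene-10-[(4,4,5,5-tetramethyl-1,3,2-dioxaborolan-2-yl)oxy]-6-[(triethylsilyl)oxy]cycloundec-1-ene-1-carboxylate | C=C1CC/C=C(/C(=O)OC(C)(C)C)C[C@@H](OB2OC(C)(C)C(C)(C)O2)CC(C)(C)C[C@@H]1O[Si](CC)(CC)CC | intermediate
13 | tert-butyl (1E,6S,10S)-10-hydroxy-8,8-dimethyl-5-methylidene-6-[(triethylsilyl)oxy]cycloundec-1-ene-1-carboxylate | C=C1CC/C=C(/C(=O)OC(C)(C)C)C[C@@H](O)CC(C)(C)C[C@@H]1O[Si](CC)(CC)CC | intermediate
14 | 3-methylbutanoic anhydride | CC(C)CC(=O)OC(=O)CC(C)C | starting material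
15 | tert-butyl (1E,6S,10S)-8,8-dimethyl-5-methylidene-10-[(3-methylbutanoyl)oxy]-6-[(triethylsilyl)oxy]cycloundec-1-ene-1-carboxylate | C=C1CC/C=C(/C(=O)OC(C)(C)C)C[C@@H](OC(=O)CC(C)C)CC(C)(C)C[C@@H]1O[Si](CC)(CC)CC | intermediate
16 | trimethylsilyl (1E,6S,10S)-8,8-dimethyl-5-methylidene-10-[(3-methylbutanoyl)oxy]-6-[(triethylsilyl)oxy]cycloundec-1-ene-1-carboxylate | C=C1CC/C=C(/C(=O)O[Si](C)(C)C)C[C@@H](OC(=O)CC(C)C)CC(C)(C)C[C@@H]1O[Si](CC)(CC)CC | intermediate
17 | (1E,6S,10S)-6-hydroxy-8,8-dimethyl-5-methylidene-10-[(3-methylbutanoyl)oxy]cycloundec-1-ene-1-carboxylic acid (CNP0400752.1) | C=C1CC/C=C(/C(=O)O)C[C@@H](OC(=O)CC(C)C)CC(C)(C)C[C@@H]1O | target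

**Step count and risks**

Total step count: 10. Longest linear sequence: 9 (steps 2 to 10, from 3).

Step 6 is risky because this substrate class is untested for asymmetric copper–boryl substitution. The product acrylate is itself a Michael acceptor, so over-borylation or boryl migration to the primary isomer is possible; alkoxide may attack the bromide; and the ee is unknown. The fallback sets out from 5 and comes back at 9. Olefination of 5 with tert-butyl diethylphosphonoacetate (LiCl, DBU) gives tert-butyl (2E)-6-iodohepta-2,6-dienoate F1. Asymmetric β-borylation (CuCl, NaOtBu, (R)-2,2′-bis(di-p-tolylphosphino)-1,1′-binaphthyl, B2pin2, MeOH, THF) gives tert-butyl (3R)-6-iodo-3-(4,4,5,5-tetramethyl-1,3,2-dioxaborolan-2-yl)hept-6-enoate F2. Enolisation with LiN(iPr)2 and trapping with dimethylmethylideneammonium iodide gives tert-butyl (3R)-2-[(dimethylamino)methyl]-6-iodo-3-(4,4,5,5-tetramethyl-1,3,2-dioxaborolan-2-yl)hept-6-enoate F3. MeI gives [(3R)-2-(tert-butoxycarbonyl)-6-iodo-3-(4,4,5,5-tetramethyl-1,3,2-dioxaborolan-2-yl)hept-6-en-1-yl]trimethylammonium iodide F4, and elimination with NaHCO3 returns 9. The stereocentre then comes from an established enoate borylation, and the methylidene is installed afterwards.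

Step 7 is risky for four reasons:
- the coupling is run on a dialdehyde in the presence of an allylboronate;
- turnover with Et3SiCl is slower than with Me3SiCl;
- bis-adduct and premature allylboration are possible;
- the sense and level of induction at C7 are unverified.

The fallback sets out from 1 and 9 and comes back at 11. Oxidation of 1 with PhI(OAc)2 and catalytic 2,2,6,6-tetramethylpiperidin-1-oxyl gives 4,4-dimethyloxan-2-one F5, and iBu2AlH gives 4,4-dimethyloxan-2-ol F6. Stoichiometric asymmetric coupling of 9 with this lactol (CrCl2, the same sulfonamide ligand, Et3N, catalytic NiCl2, THF) gives tert-butyl (3R,7S)-7,11-dihydroxy-9,9-dimethyl-2,6-dimethylidene-3-(4,4,5,5-tetramethyl-1,3,2-dioxaborolan-2-yl)undecanoate F7. Et3SiOTf/2,6-lutidine gives tert-butyl (3R,7S)-9,9-dimethyl-2,6-dimethylidene-3-(4,4,5,5-tetramethyl-1,3,2-dioxaborolan-2-yl)-7,11-bis[(triethylsilyl)oxy]undecanoate F8. Swern oxidation, which converts only the primary triethylsilyl ether into the aldehyde, gives 11. The lactol replaces the excess dialdehyde and the silyl chloride turnover.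

Step 8 is risky for four reasons:
- allylboration has not been used to close an 11-membered ring, and oligomerisation competes;
- a boat or alternative chair would give the C10 epimer or the ring-trans enoate;
- the C6 centre may be mismatched;
- Sc(OTf)3 could desilylate or lactonise.

The fallback sets out from 1 and 9 and comes back at 15; it makes the same C–C bond intermolecularly and closes the ring at C5–C6 instead. Monosilylation of 1 (NaH, tBuMe2SiCl) gives 5-[(tert-butyldimethylsilyl)oxy]-3,3-dimethylpentan-1-ol F9, and Swern oxidation gives 5-[(tert-butyldimethylsilyl)oxy]-3,3-dimethylpentanal F10. Sc(OTf)3-catalysed addition of 9 gives, through the borate tert-butyl (2E)-2-[(2S)-6-[(tert-butyldimethylsilyl)oxy]-4,4-dimethyl-2-[(4,4,5,5-tetramethyl-1,3,2-dioxaborolan-2-yl)oxy]hexyl]-6-iodohepta-2,6-dienoate F11, the alcohol tert-butyl (2E)-2-[(2S)-6-[(tert-butyldimethylsilyl)oxy]-2-hydroxy-4,4-dimethylhexyl]-6-iodohepta-2,6-dienoate F12. Acylation with 14 gives tert-butyl (2E)-2-[(2S)-6-[(tert-butyldimethylsilyl)oxy]-4,4-dimethyl-2-[(3-methylbutanoyl)oxy]hexyl]-6-iodohepta-2,6-dienoate F13. HF·pyridine gives tert-butyl (2E)-2-[(2S)-6-hydroxy-4,4-dimethyl-2-[(3-methylbutanoyl)oxy]hexyl]-6-iodohepta-2,6-dienoate F14, and Dess–Martin oxidation gives tert-butyl (2E)-2-[(2S)-4,4-dimethyl-2-[(3-methylbutanoyl)oxy]-6-oxohexyl]-6-iodohepta-2,6-dienoate F15. Asymmetric chromium-mediated macrocyclisation (CrCl2, the sulfonamide ligand, Et3N, catalytic NiCl2, THF, high dilution) gives tert-butyl (1E,6S,10S)-6-hydroxy-8,8-dimethyl-5-methylidene-10-[(3-methylbutanoyl)oxy]cycloundec-1-ene-1-carboxylate F16. Et3SiCl/imidazole converts it into 15.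

**Further compounds**

F1 | step 6 | tert-butyl (2E)-6-iodohepta-2,6-dienoate | C=C(I)CC/C=C/C(=O)OC(C)(C)C
F2 | step 6 | tert-butyl (3R)-6-iodo-3-(4,4,5,5-tetramethyl-1,3,2-dioxaborolan-2-yl)hept-6-enoate | C=C(I)CC[C@@H](B1OC(C)(C)C(C)(C)O1)CC(=O)OC(C)(C)C
F3 | step 6 | tert-butyl (3R)-2-[(dimethylamino)methyl]-6-iodo-3-(4,4,5,5-tetramethyl-1,3,2-dioxaborolan-2-yl)hept-6-enoate | C=C(I)CC[C@@H](B1OC(C)(C)C(C)(C)O1)C(CN(C)C)C(=O)OC(C)(C)C
F4 | step 6 | [(3R)-2-(tert-butoxycarbonyl)-6-iodo-3-(4,4,5,5-tetramethyl-1,3,2-dioxaborolan-2-yl)hept-6-en-1-yl]trimethylammonium iodide | C=C(I)CC[C@@H](B1OC(C)(C)C(C)(C)O1)C(C[N+](C)(C)C)C(=O)OC(C)(C)C.[I-]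
F5 | step 7 | 4,4-dimethyloxan-2-one | O=C1CC(C)(C)CCO1
F6 | step 7 | 4,4-dimethyloxan-2-ol | OC1CC(C)(C)CCO1
F7 | step 7 | tert-butyl (3R,7S)-7,11-dihydroxy-9,9-dimethyl-2,6-dimethylidene-3-(4,4,5,5-tetramethyl-1,3,2-dioxaborolan-2-yl)undecanoate | OCCC(C)(C)C[C@H](O)C(=C)CC[C@@H](B1OC(C)(C)C(C)(C)O1)C(=C)C(=O)OC(C)(C)C
F8 | step 7 | tert-butyl (3R,7S)-9,9-dimethyl-2,6-dimethylidene-3-(4,4,5,5-tetramethyl-1,3,2-dioxaborolan-2-yl)-7,11-bis[(triethylsilyl)oxy]undecanoate | CC[Si](CC)(CC)OCCC(C)(C)C[C@H](O[Si](CC)(CC)CC)C(=C)CC[C@@H](B1OC(C)(C)C(C)(C)O1)C(=C)C(=O)OC(C)(C)C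
F9 | step 8 | 5-[(tert-butyldimethylsilyl)oxy]-3,3-dimethylpentan-1-ol | CC(C)(C)[Si](C)(C)OCCC(C)(C)CCO
F10 | step 8 | 5-[(tert-butyldimethylsilyl)oxy]-3,3-dimethylpentanal | CC(C)(C)[Si](C)(C)OCCC(C)(C)CC=O
F11 | step 8 | tert-butyl (2E)-2-[(2S)-6-[(tert-butyldimethylsilyl)oxy]-4,4-dimethyl-2-[(4,4,5,5-tetramethyl-1,3,2-dioxaborolan-2-yl)oxy]hexyl]-6-iodohepta-2,6-dienoate | C=C(I)CC/C=C(/C(=O)OC(C)(C)C)C[C@@H](OB1OC(C)(C)C(C)(C)O1)CC(C)(C)CCO[Si](C)(C)C(C)(C)C
F12 | step 8 | tert-butyl (2E)-2-[(2S)-6-[(tert-butyldimethylsilyl)oxy]-2-hydroxy-4,4-dimethylhexyl]-6-iodohepta-2,6-dienoate | C=C(I)CC/C=C(/C(=O)OC(C)(C)C)C[C@@H](O)CC(C)(C)CCO[Si](C)(C)C(C)(C)C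
F13 | step 8 | tert-butyl (2E)-2-[(2S)-6-[(tert-butyldimethylsilyl)oxy]-4,4-dimethyl-2-[(3-methylbutanoyl)oxy]hexyl]-6-iodohepta-2,6-dienoate | C=C(I)CC/C=C(/C(=O)OC(C)(C)C)C[C@@H](OC(=O)CC(C)C)CC(C)(C)CCO[Si](C)(C)C(C)(C)C
F14 | step 8 | tert-butyl (2E)-2-[(2S)-6-hydroxy-4,4-dimethyl-2-[(3-methylbutanoyl)oxy]hexyl]-6-iodohepta-2,6-dienoate | C=C(I)CC/C=C(/C(=O)OC(C)(C)C)C[C@@H](OC(=O)CC(C)C)CC(C)(C)CCO
F15 | step 8 | tert-butyl (2E)-2-[(2S)-4,4-dimethyl-2-[(3-methylbutanoyl)oxy]-6-oxohexyl]-6-iodohepta-2,6-dienoate | C=C(I)CC/C=C(/C(=O)OC(C)(C)C)C[C@@H](OC(=O)CC(C)C)CC(C)(C)CC=O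
F16 | step 8 | tert-butyl (1E,6S,10S)-6-hydroxy-8,8-dimethyl-5-methylidene-10-[(3-methylbutanoyl)oxy]cycloundec-1-ene-1-carboxylate | C=C1CC/C=C(/C(=O)OC(C)(C)C)C[C@@H](OC(=O)CC(C)C)CC(C)(C)C[C@@H]1O
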